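Substrate in the dawn run ran down to 6.2% of its charge and stayed far above the scatter of 0.3 percentage points, and that level was what I carried to the new flask.

| flask | substrate | remark | time |
|---|---|---|---|
| dawn | 0.028 M | run made earlier |  |
| flask | 0.019 M |  | 10 d |

- dawn (time / h: substrate / %, side product / %): 4.00: 40.6, 7.2; 6.00: 34.5, 8.6; 10.0: 23.9, 10.8; 20.0: 11.5, 12.3; 30.0: 7.1, 12.0; 50.0: 6.2, 12.0

(readings scatter by 0.3 percentage points)

- a species is counted by the substrate in it: one side product counts as three
- the reaction counts as stopped when no species that holds the substrate changes by six tenths of a point or more over the second half of the time
- what has gone from substrate into another species counts as reacted, even if it can come back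

- which holds at 10 d: what has brought the reaction to rest, or that it has not come to rest (all of the substrate has reacted / it is still moving / forward and back rates have come level)
- part of the substrate gone at 10 d
- the side product standing at 10 d, as a percentage of the substrate charged

The dawn curve began steeply: by 4.00 h substrate had lost 59.4% of the charge, while side product stood at 7.2%, which left 52.2% in no column. Substrate crossed side product near 20.0 h, at 11.5% against 12.3%, and side product ended flat at 12.0%. Measured from the level, substrate's distance shrank from 18 points at 10.0 h to 5.3 points at 20.0 h, so I read a half-life of 5.75 h. The flask's 10 d is 41.7 such half-lives, so I expected rest, and I read the level as equilibrium rather than a limiting reagent running out.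

My rule rested on 13.2, the standing ratio [unseen]/[substrate] at rest, as read from the last dawn reading with its scatter. If the unseen species holds one substrate, the charge cancels from the ratio, and free substrate is the charge less side product, divided by one plus the ratio. With side product taken from none to the dawn level, I estimated conversion in the flask at 93.0% to 93.8%, a span that was no bound because the ratio was a scattered reading.

The forecast said forward and back rates have come level, with 93.4% gone and 7% side product: “Substrate sits well above zero, so this looks like equilibrium, not exhaustion.”

    2 substrate ⇌ target (K = 17.0 L mol⁻¹, k = 7.60 L mol⁻¹ h⁻¹)
    substrate + target → side product (k = 3.60 L mol⁻¹ h⁻¹)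
    substrate ⇌ dormant form (K = 15.0, k = 0.140 h⁻¹)
    target ⇌ isomer of the product (K = 0.320, k = 0.0130 h⁻¹)

The flask gave forward and back rates have come level, with 94.2% gone and 7.18% side product. Over the second half of the time the largest change in any share was 0.15 points, less than the scatter of a reading. The ratio of 13.2 with that side product gives 6.54% free substrate, but the flask held 5.8%, so its conversion stood above the top of my span, 93.8%. A neighbour flask charged with 0.048 M reached 23.2% side product, for which the ratio gives 5.41%, and it held 4.7%.

The runs were computed from invented constants; scatter was added.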